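**Strategy**

The six-membered ring is an enolised cyclohexane-1,3,5-trione: carbonyl-type carbons C1, C3, C5 alternate with nucleophilic carbons C2 (acylated), C4 (prenylated) and C6 (quaternary, OMe). This alternation is exploited in a [4+2] annulation that forms C1–C6 and C4–C5 in one operation. The precursors are a four-membered ring, 3-ethoxy-4-prenylcyclobutenone (C1–C4), and the lithium enolate of a chiral 2-methoxy-2-prenylacetate (C5, C6). Enolate 1,2-addition creates C6 under auxiliary control, oxyanion-accelerated 4π ring opening unmasks a dienolate, and Dieckmann closure onto the auxiliary ester expels the auxiliary. Enol ether hydrolysis and acylation at C2 then give the target.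

Key step: step 4

Remark: 5-methylhex-4-enoic acid is taken as a catalogue compound, and the enol tautomers of the cyclic triketones are treated as one compound, drawn in the tautomer of the target.

**Route**

Step 1
Reactants: 1 5-methylhex-4-enoic acid; 2 ethoxyacetylene
Product: 5 3-ethoxy-4-(3-methylbut-2-en-1-yl)cyclobut-2-en-1-one (racemic), via acid chloride 3 (not isolated), via prenylketene 4 (not isolated)
Conditions: (COCl)2, cat. DMF, CH2Cl2, 0 to 23 °C, evaporate; then 2 (2.5 equiv), Et3N (slow addition), Et2O, 23 to 35 °C
Reagents that add atoms: none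
Why: Dehydrochlorination of the acid chloride gives a monoalkylketene that is trapped in a thermal ketene–ynol ether [2+2] cycloaddition; the nucleophilic CH carbon of the alkyne bonds to the ketene carbonyl carbon, which places ethoxy at C3 and prenyl at C4 of the cyclobutenone (racemic, both enantiomers serve in step 4).

Step 2
Reactants: 6 (1S,2R)-2-phenylcyclohexan-1-ol; 7 methoxyacetyl chloride
Product: 8 (1S,2R)-2-phenylcyclohexyl 2-methoxyacetate
Conditions: pyridine, cat. DMAP, CH2Cl2, 0 to 23 °C
Reagents that add atoms: none
Why: DMAP-catalysed acylation of a secondary alcohol by an acid chloride; the two stereocentres of the auxiliary are not touched.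

Step 3
Reactants: 8 (1S,2R)-2-phenylcyclohexyl 2-methoxyacetate; 9 1-bromo-3-methylbut-2-ene (prenyl bromide)
Product: 11 (1S,2R)-2-phenylcyclohexyl 2-methoxy-5-methylhex-4-enoate (both epimers at C2), via lithium enolate 10 (not isolated)
Conditions: LiN(iPr)2, THF, −78 °C; then 9, DMPU, −78 to −20 °C
Reagents that add atoms: none
Why: Alkylation of a lithium-chelated glycolate ester enolate with an allylic bromide (SN2 at the primary carbon); the new centre forms as a mixture of epimers, which is of no consequence because it becomes trigonal again in step 4.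

Step 4
Reactants: 11 (1S,2R)-2-phenylcyclohexyl 2-methoxy-5-methylhex-4-enoate; 5 3-ethoxy-4-(3-methylbut-2-en-1-yl)cyclobut-2-en-1-one
Product: 16 (6S)-3,5-dihydroxy-6-methoxy-4,6-bis(3-methylbut-2-en-1-yl)cyclohexa-2,4-dien-1-one, via lithium enolate 12 (not isolated), via cyclobutenoxide adduct 13 (not isolated), via dienolate 14 (not isolated), via ethyl enol ether lithium salt 15 (not isolated)
Conditions: LiN(iPr)2 (1.1 equiv), THF, −78 °C; rac-5 (2 equiv), −78 to 23 °C; then 2 M aq HCl, THF, 23 °C
Reagents that add atoms: water, O
Why: Proposed new method: the lithium-chelated enolate 12 (methoxy cis to the oxido group, lithium bridging both oxygens) should add 1,2 to the strained ketone of 5, which cannot be enolised without forming an antiaromatic oxidocyclobutadiene, to give alkoxide 13 (first bond, C1–C6); 13 should then undergo oxyanion-accelerated conrotatory 4π electrocyclic ring opening with the oxido group rotating outward, so that the new quaternary carbon sits cis to the diene chain in dienolate 14, whose γ-carbon attacks the auxiliary ester in a Dieckmann acyl substitution (second bond, C4–C5; the six-membered ring closes 6-exo-trig) with loss of the auxiliary alkoxide, which deprotonates C4–H and renders the sequence irreversible. The closest known reaction types are the alkoxide-accelerated ring opening and reclosure cascades of organolithium adducts of cyclobutenones and squarate esters and the γ-acylation of vinylogous ester dienolates; what is new is their union with an ester enolate into a [4+2] annulation. The only stereocentre that survives is C6, set in the addition step by the (1S,2R)-2-phenylcyclohexyl group: in the s-cis ester conformer of 12, with the carbinol C–H eclipsing the enolate C–O bond, the phenyl ring covers the Si face of the enolate carbon, the ketone is taken up on the Re face, and this corresponds to 6S in the product. The carbinol and prenyl-bearing carbons of 13 become trigonal again, so that both enantiomers of 5 converge on one product, and the excess of racemic 5 lets the enolate select its matched partner. The step needs 1,2- over 1,4-addition (hard lithium enolate against a ketone that is far more electrophilic than the vinylogous ester carbon) and closure through the γ-carbon of 14 (attack through the α-carbon would give a four-membered ring). Aqueous acid finally cleaves the ethyl vinylogous ester of 15 to the free enol of 16.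

Step 5
Reactants: 16 (6S)-3,5-dihydroxy-6-methoxy-4,6-bis(3-methylbut-2-en-1-yl)cyclohexa-2,4-dien-1-one; 17 3-phenylpropanoyl chloride
Product: 19 (6S)-3,5-dihydroxy-6-methoxy-4,6-bis(3-methylbut-2-en-1-yl)-2-(3-phenylpropanoyl)cyclohexa-2,4-dien-1-one (the target), via enol ester 18 (not isolated)
Conditions: Et3N, CH2Cl2, 0 °C; then DMAP (0.3 equiv), 23 °C
Reagents that add atoms: none
Why: O-acylation of the enolised trione followed by DMAP-catalysed O-to-C acyl migration (Fries-type rearrangement of 1,3-dione enol esters) should deliver the acyl group to C2, the only unsubstituted carbon between two carbonyls, where the product is held as a stabilised triketone enolate; the quaternary stereocentre is not involved.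

**Compound list**

1 | 5-methylhex-4-enoic acid | CC(C)=CCCC(=O)O | starting material
2 | ethoxyacetylene (ethyl ethynyl ether) | CCOC#C | starting material
3 | 5-methylhex-4-enoyl chloride | CC(C)=CCCC(=O)Cl | intermediate (not isolated)
4 | 5-methylhexa-1,4-dien-1-one (prenylketene) | CC(C)=CCC=C=O | intermediate (not isolated)
5 | rac-3-ethoxy-4-(3-methylbut-2-en-1-yl)cyclobut-2-en-1-one | CCOC1=CC(=O)C1CC=C(C)C | intermediate
6 | (1S,2R)-2-phenylcyclohexan-1-ol (trans) | O[C@H]1CCCC[C@@H]1c1ccccc1 | starting material
7 | methoxyacetyl chloride | COCC(=O)Cl | starting material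
8 | (1S,2R)-2-phenylcyclohexyl 2-methoxyacetate | COCC(=O)O[C@H]1CCCC[C@@H]1c1ccccc1 | intermediate
9 | 1-bromo-3-methylbut-2-ene (prenyl bromide) | CC(C)=CCBr | starting material
10 | lithium enolate of 8 (methoxy cis to oxido, lithium-chelated) | [Li+].CO/C=C(\[O-])O[C@H]1CCCC[C@@H]1c1ccccc1 | intermediate (not isolated)
11 | (1S,2R)-2-phenylcyclohexyl 2-methoxy-5-methylhex-4-enoate, both epimers at C2 | COC(CC=C(C)C)C(=O)O[C@H]1CCCC[C@@H]1c1ccccc1 | intermediate
12 | lithium enolate of 11 (methoxy cis to oxido, lithium-chelated) | [Li+].CO/C(CC=C(C)C)=C(\[O-])O[C@H]1CCCC[C@@H]1c1ccccc1 | intermediate (not isolated)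
13 | lithium 3-ethoxy-1-[(2R)-2-methoxy-5-methyl-1-oxo-1-{[(1S,2R)-2-phenylcyclohexyl]oxy}hex-4-en-2-yl]-4-(3-methylbut-2-en-1-yl)cyclobut-2-en-1-olate (oxido cis to the ring prenyl group; one diastereomer from each enantiomer of 5) | [Li+].CCOC1=CC([O-])([C@](OC)(CC=C(C)C)C(=O)O[C@H]2CCCC[C@@H]2c2ccccc2)C1CC=C(C)C | intermediate (not isolated)
14 | lithium (2R,3E,5E)-5-ethoxy-2-methoxy-9-methyl-2-(3-methylbut-2-en-1-yl)-1-oxo-1-{[(1S,2R)-2-phenylcyclohexyl]oxy}deca-3,5,8-trien-3-olate | [Li+].[O-]/C(=C/C(OCC)=C\CC=C(C)C)[C@](OC)(CC=C(C)C)C(=O)O[C@H]1CCCC[C@@H]1c1ccccc1 | intermediate (not isolated)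
15 | lithium (6S)-3-ethoxy-6-methoxy-2,6-bis(3-methylbut-2-en-1-yl)-5-oxocyclohexa-1,3-dien-1-olate | [Li+].CO[C@]1(CC=C(C)C)C(=O)C=C(OCC)C(CC=C(C)C)=C1[O-] | intermediate (not isolated)
16 | (6S)-3,5-dihydroxy-6-methoxy-4,6-bis(3-methylbut-2-en-1-yl)cyclohexa-2,4-dien-1-one | CO[C@]1(CC=C(C)C)C(=O)C=C(O)C(CC=C(C)C)=C1O | intermediate
17 | 3-phenylpropanoyl chloride | O=C(Cl)CCc1ccccc1 | starting material
18 | (4S)-5-hydroxy-4-methoxy-4,6-bis(3-methylbut-2-en-1-yl)-3-oxocyclohexa-1,5-dien-1-yl 3-phenylpropanoate (regioisomeric enol esters converge) | CO[C@]1(CC=C(C)C)C(=O)C=C(OC(=O)CCc2ccccc2)C(CC=C(C)C)=C1O | intermediate (not isolated)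
19 | (6S)-3,5-dihydroxy-6-methoxy-4,6-bis(3-methylbut-2-en-1-yl)-2-(3-phenylpropanoyl)cyclohexa-2,4-dien-1-one | CO[C@]1(CC=C(C)C)C(=O)C(C(=O)CCc2ccccc2)=C(O)C(CC=C(C)C)=C1O | target

**Count and risks**

Total step count: 5. Longest linear sequence: 4 steps (steps 2, 3, 4, 5); step 1 is a one-step branch that joins in step 4.

Steps most likely to fail:

1. Step 4 (the step with the new method). What may go wrong:
- The crowded aldolate 13 may revert to enolate and ketone before it opens. Face selectivity at the enolate carbon would then leak away or appear with the opposite sense; in the latter case the (1R,2S) alcohol would replace 6.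
- The Dieckmann closure onto the hindered ester may be slow and leave open-chain material.

Fallback with known chemistry, setting out from 17 and 9 and returning at 19: phloroglucinol (benzene-1,3,5-triol, Oc1cc(O)cc(O)c1, commercial) is acylated with 17 (AlCl3, nitrobenzene, 60 °C; Friedel–Crafts) to 3-phenyl-1-(2,4,6-trihydroxyphenyl)propan-1-one F1. Twofold C-prenylation of its phenolate with 9 (aq KOH, 0 °C) should give 3-phenyl-1-[2,4,6-trihydroxy-3,5-bis(3-methylbut-2-en-1-yl)phenyl]propan-1-one F2. Oxidative dearomatisation with PhI(OAc)2 in MeOH at −40 °C should deliver methanol to one of the two equivalent prenyl-bearing ring carbons and give racemic 3,5-dihydroxy-6-methoxy-4,6-bis(3-methylbut-2-en-1-yl)-2-(3-phenylpropanoyl)cyclohexa-2,4-dien-1-one F3. From F3, 19 is obtained by preparative HPLC on a chiral stationary phase.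

2. Step 1. What may go wrong: dimerisation and oligomerisation of the monoalkylketene in the presence of the amine base may outrun the cycloaddition.

Fallback setting out from 9 and returning at 5: tert-butoxyacetylene (CC(C)(C)OC#C) is lithiated (n-BuLi, THF, −78 °C) and alkylated with 9 (DMPU, to 0 °C) to 1-tert-butoxy-5-methylhex-4-en-1-yne F4. Warming F4 with an excess of 2 in toluene at 70 °C should release 2-methylpropene by a retro-ene reaction and generate ketene 4 slowly and without base. Ketene 4 is then intercepted by 2 in the same [2+2] cycloaddition to give 5.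

3. Step 5. What may go wrong: acylation at several enol oxygens without clean migration to carbon, or over-acylation.

Fallback setting out from 16 and returning at 19: 16 is silylated (Me3SiCl, Et3N, CH2Cl2) to (6S)-6-methoxy-4,6-bis(3-methylbut-2-en-1-yl)-3,5-bis(trimethylsilyloxy)cyclohexa-2,4-dien-1-one F5. Its siloxydiene carbon C2 is acylated directly with 17 under ZnCl2 mediation (CH2Cl2/Et2O, 0 to 23 °C; acylation of a silyl enol ether by an acid chloride). Aqueous work-up removes the remaining silyl group to give 19.

**Further compounds**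

F1 | step 4 | 3-phenyl-1-(2,4,6-trihydroxyphenyl)propan-1-one | O=C(CCc1ccccc1)c1c(O)cc(O)cc1O
F2 | step 4 | 3-phenyl-1-[2,4,6-trihydroxy-3,5-bis(3-methylbut-2-en-1-yl)phenyl]propan-1-one | O=C(CCc1ccccc1)c1c(O)c(CC=C(C)C)c(O)c(CC=C(C)C)c1O
F3 | step 4 | rac-3,5-dihydroxy-6-methoxy-4,6-bis(3-methylbut-2-en-1-yl)-2-(3-phenylpropanoyl)cyclohexa-2,4-dien-1-one | COC1(CC=C(C)C)C(=O)C(C(=O)CCc2ccccc2)=C(O)C(CC=C(C)C)=C1O
F4 | step 1 | 1-tert-butoxy-5-methylhex-4-en-1-yne | CC(C)=CCC#COC(C)(C)C
F5 | step 5 | (6S)-6-methoxy-4,6-bis(3-methylbut-2-en-1-yl)-3,5-bis(trimethylsilyloxy)cyclohexa-2,4-dien-1-one | CO[C@]1(CC=C(C)C)C(=O)C=C(O[Si](C)(C)C)C(CC=C(C)C)=C1O[Si](C)(C)C
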